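Cuts: the ester C–O bonds at C1′ (angelate) and C3 (acetate), the O–CH3 bond of the methyl ester, the Cα=CH2 double bond, the aryl bond C5–C1′ and, at the centre, the bond Cα–C2.
Enabling feature: C3–O and C2–Cα stand cis on the dihydrofuran ring, so the chain O–C3–C2–Cα–C(=O) can be closed to a cis-fused γ-lactone. Undoing Cα–C2 then leaves a C3-bound diazo ester whose carbene carbon lies 1,5 to a C2–H bond made hydridic by O1.
Forward: the benzofuranone bicycle is bought, its ketone is reduced, C3–OH is acylated and diazotised, and rhodium-carbenoid C–H insertion closes the lactone as the third ring.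
Cα carries a diethyl phosphonate through the insertion, because a plain lactone enolate would expel O1 as aryloxide. The phosphonate later gives Cα=CH2 by olefination of formaldehyde without a free enolate.
Then follow the C5 side chain (Stille coupling, ketone reduction, silylation), olefination, lactone opening to the methyl ester, C3 acetylation, desilylation and the angelate last.
Stereochemistry: C3 and C1′ come from catalyst-controlled transfer hydrogenation (opposite catalyst enantiomers), C2 is relayed from C3 by the obligatory cis five–five fusion, and the Z-alkene is bought with angelic acid.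
Key step: step 4

Remark: atoms follow benzofuran numbering (O1, C2, C3, C3a, C4–C7, C7a), Cα is the acrylate carbon on C2 and C1′ the side-chain carbinol carbon; the target reads as (2S,3S) with the C2 and C3 substituents cis, (1′S) and Z; the phosphorus-bearing Cα of the α-phosphono lactones is assumed to settle as the convex-face epimer and is drawn so, although it is labile and its configuration has no consequence.

Step 1
Reactants: 1 5-bromobenzofuran-3(2H)-one
Product: 2 (S)-5-bromo-2,3-dihydrobenzofuran-3-ol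
Conditions: RuCl[(R,R)-TsDPEN](p-cymene) (1 mol %), HCO2H/Et3N (5:2), CH2Cl2, 25 °C
Reagents that add atoms: none
Why: Noyori–Ikariya asymmetric transfer hydrogenation of an aryl ketone, in which the (R,R)-catalyst (divalent ruthenium) delivers hydride and proton to the carbonyl face fixed by the CH–π contact between its η6-arene and the fused benzene ring, the same spatial sense that gives (R)-1-indanol, the descriptor reading S here only because C2, bearing O1, outranks C3a, while the buffered medium spares the dehydration-prone benzylic alcohol.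

Step 2
Reactants: 2 (S)-5-bromo-2,3-dihydrobenzofuran-3-ol; 3 2-(diethoxyphosphoryl)acetic acid
Product: 4 (S)-5-bromo-2,3-dihydrobenzofuran-3-yl 2-(diethoxyphosphoryl)acetate
Conditions: DCC, DMAP (cat.), CH2Cl2, 0 °C → rt
Reagents that add atoms: none
Why: Steglich esterification forms the acyl–O bond without touching the C3–O bond, so the configuration is kept, and the near-neutral medium avoids loss of the benzylic oxygen with aromatisation to the benzofuran.

Step 3
Reactants: 4 (S)-5-bromo-2,3-dihydrobenzofuran-3-yl 2-(diethoxyphosphoryl)acetate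
Product: 5 (S)-5-bromo-2,3-dihydrobenzofuran-3-yl 2-diazo-2-(diethoxyphosphoryl)acetate
Conditions: LiN(SiMe3)2 (1.05 equiv), THF, −78 °C; p-ABSA, −78 °C → rt
Reagents that add atoms: 4-acetamidobenzenesulfonyl azide (p-ABSA), CC(=O)Nc1ccc(cc1)S(=O)(=O)N=[N+]=[N-]
Why: Regitz diazo transfer, in which one equivalent of amide base removes only the proton between P=O and C=O, the stabilised anion attacks the terminal azide nitrogen and the triazene collapses to diazo compound and sulfonamide, leaving no strong base to trigger elimination across C2–C3.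

Step 4
Reactants: 5 (S)-5-bromo-2,3-dihydrobenzofuran-3-yl 2-diazo-2-(diethoxyphosphoryl)acetate
Product: 6 diethyl [(3S,3aR,8bS)-7-bromo-2-oxo-2,3,3a,8b-tetrahydrofuro[3,2-b]benzofuran-3-yl]phosphonate (cis-fused tricyclic lactone)
Conditions: Rh2(O2CC7H15)4 (2 mol %), 4 Å MS, CH2Cl2 (0.02 M), 45 °C, sealed vessel
Reagents that add atoms: none
Why: Dirhodium tetraoctanoate (divalent rhodium) binds the diazo carbon of 5, N2 leaves, and the electrophilic carbenoid carbon Cα inserts into a C2–H bond through a concerted, hydride-transfer-like three-centre transition state that makes Cα–C2 and Cα–H together. The closest known reaction type is the rhodium-catalysed intramolecular C–H insertion of alkyl 2-diazo-2-(diethoxyphosphoryl)acetates to α-phosphono-γ-butyrolactones, a relative of the diazoacetate-to-γ-lactone insertion of cyclic secondary alcohols. The one ring closed is the γ-lactone O–C3–C2–Cα–C(=O), formed by 1,5-insertion, that is by bonding the carbene carbon to the fifth atom of the chain Cα–C(=O)–O–C3–C2 through a five-membered cyclic array. C2 is controlled by C3, since only the C2–H bond on the face that carries the ester oxygen can reach the carbenoid, insertion goes with retention and a trans five–five fusion is too strained to form, so 3S is copied into the cis ring fusion, whereas Cα is a labile centre that should settle with phosphorus on the convex face and is erased in step 8. The step needs C2–H insertion to outrun insertion into C3–H (β-lactone), cyclopropanation of the C3a–C4 arene bond and carbene dimerisation. O1 raises the hydridic character of C2–H while the acyloxy oxygen lowers that of C3–H, C2 holds the only sp3 C–H bonds in a 1,5-relationship, the bromine and the strain of a cyclopropane at the ring-fusion carbon C3a hold the arene back, and dilution suppresses dimers.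

Step 5
Reactants: 6 diethyl [(3S,3aR,8bS)-7-bromo-2-oxo-2,3,3a,8b-tetrahydrofuro[3,2-b]benzofuran-3-yl]phosphonate; 7 tributyl(1-ethoxyvinyl)stannane
Product: 9 diethyl [(3S,3aR,8bS)-7-acetyl-2-oxo-2,3,3a,8b-tetrahydrofuro[3,2-b]benzofuran-3-yl]phosphonate, via ethoxyvinyl arene 8 (not isolated)
Conditions: Pd(PPh3)4 (5 mol %), toluene, 100 °C; then 1 M HCl, THF, rt
Reagents that add atoms: water, O
Why: Migita–Kosugi–Stille coupling at the aryl bromide (oxidative addition to zerovalent palladium, transmetalation, reductive elimination) runs without base, so the acidic Cα–H next to the β-aryloxy group is left alone, and brief aqueous acid hydrolyses the enol ether to the methyl ketone before any allylic aryl ether exists that palladium could ionise.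

Step 6
Reactants: 9 diethyl [(3S,3aR,8bS)-7-acetyl-2-oxo-2,3,3a,8b-tetrahydrofuro[3,2-b]benzofuran-3-yl]phosphonate
Product: 10 diethyl [(3S,3aR,8bS)-7-[(S)-1-hydroxyethyl]-2-oxo-2,3,3a,8b-tetrahydrofuro[3,2-b]benzofuran-3-yl]phosphonate
Conditions: RuCl[(S,S)-TsDPEN](p-cymene) (1 mol %), HCO2H/Et3N (5:2), CH2Cl2, 30 °C
Reagents that add atoms: none
Why: Noyori–Ikariya asymmetric transfer hydrogenation of an aryl methyl ketone, for which the (S,S)-catalyst gives the (S)-1-arylethanol under pure catalyst control because the ring stereocentres are remote, while lactone and phosphonate are inert and the acidic buffer keeps Cα protonated.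

Step 7
Reactants: 10 diethyl [(3S,3aR,8bS)-7-[(S)-1-hydroxyethyl]-2-oxo-2,3,3a,8b-tetrahydrofuro[3,2-b]benzofuran-3-yl]phosphonate
Product: 11 diethyl [(3S,3aR,8bS)-7-[(S)-1-(tert-butyldimethylsilyloxy)ethyl]-2-oxo-2,3,3a,8b-tetrahydrofuro[3,2-b]benzofuran-3-yl]phosphonate
Conditions: TBSCl, imidazole, DMF, rt
Reagents that add atoms: tert-butyldimethylsilyl chloride, CC(C)(C)[Si](C)(C)Cl
Why: Standard imidazole-promoted O-silylation leaves the C1′–O bond intact, gives an ether that withstands carbonate, hydroxide and DMAP, and puts a donor instead of an acetyl group para to O1, which makes O1 a poorer leaving group in the basic steps ahead.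

Step 8
Reactants: 11 diethyl [(3S,3aR,8bS)-7-[(S)-1-(tert-butyldimethylsilyloxy)ethyl]-2-oxo-2,3,3a,8b-tetrahydrofuro[3,2-b]benzofuran-3-yl]phosphonate
Product: 12 (3aS,8bS)-7-[(S)-1-(tert-butyldimethylsilyloxy)ethyl]-3-methylene-3a,8b-dihydrofuro[3,2-b]benzofuran-2(3H)-one
Conditions: 37% aq. CH2O, K2CO3, THF, 0 °C
Reagents that add atoms: formaldehyde, C=O
Why: Horner–Wadsworth–Emmons olefination of an α-phosphono lactone, in which the small stationary amount of doubly stabilised anion is caught at once by excess formaldehyde and the adduct collapses through an oxaphosphetane, so no unstabilised enolate that could eject O1 by E1cB is ever formed and C2 and C3 stay untouched.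

Step 9
Reactants: 12 (3aS,8bS)-7-[(S)-1-(tert-butyldimethylsilyloxy)ethyl]-3-methylene-3a,8b-dihydrofuro[3,2-b]benzofuran-2(3H)-one
Product: 14 methyl 2-[(2S,3S)-5-[(S)-1-(tert-butyldimethylsilyloxy)ethyl]-3-hydroxy-2,3-dihydrobenzofuran-2-yl]acrylate, via potassium carboxylate 13 (not isolated)
Conditions: KOH (1.0 equiv), THF/H2O, 0 °C; evaporate, toluene azeotrope; MeI, DMF, 0 °C → rt
Reagents that add atoms: potassium hydroxide, [K+].[OH-]; iodomethane, CI
Why: Saponification of an α-methylene-γ-butyrolactone by acyl attack of hydroxide followed by SN2 O-alkylation of the dry potassium carboxylate, a pairing that breaks no bond at C2 or C3 and never passes through the free hydroxy acid, which would close back to the lactone.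

Step 10
Reactants: 14 methyl 2-[(2S,3S)-5-[(S)-1-(tert-butyldimethylsilyloxy)ethyl]-3-hydroxy-2,3-dihydrobenzofuran-2-yl]acrylate
Product: 15 methyl 2-[(2S,3S)-3-acetoxy-5-[(S)-1-(tert-butyldimethylsilyloxy)ethyl]-2,3-dihydrobenzofuran-2-yl]acrylate
Conditions: Ac2O, pyridine, DMAP (cat.), CH2Cl2, 0 °C (crude 14, at once)
Reagents that add atoms: acetic anhydride, CC(=O)OC(C)=O
Why: DMAP-catalysed acetylation of a secondary alcohol is fast at 0 °C, keeps the C3–O bond and thus the configuration, and caps the hydroxyl before it can attack the conjugated and therefore sluggish methyl ester.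

Step 11
Reactants: 15 methyl 2-[(2S,3S)-3-acetoxy-5-[(S)-1-(tert-butyldimethylsilyloxy)ethyl]-2,3-dihydrobenzofuran-2-yl]acrylate
Product: 16 methyl 2-[(2S,3S)-3-acetoxy-5-[(S)-1-hydroxyethyl]-2,3-dihydrobenzofuran-2-yl]acrylate
Conditions: Bu4NF/AcOH (1:1), THF, 0 °C → rt
Reagents that add atoms: none
Why: Fluoride-induced cleavage of the Si–O bond leaves the C1′–O bond and its S configuration alone, and the acetic acid buffer keeps the medium too weakly basic to remove the acetate or add to the acrylate and too weakly acidic to ionise either alkoxy-activated benzylic C–O bond.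

Step 12
Reactants: 16 methyl 2-[(2S,3S)-3-acetoxy-5-[(S)-1-hydroxyethyl]-2,3-dihydrobenzofuran-2-yl]acrylate; 17 angelic acid, (Z)-2-methylbut-2-enoic acid
Product: 19 methyl 2-[(2S,3S)-3-acetoxy-5-[(S)-1-{[(Z)-2-methylbut-2-enoyl]oxy}ethyl]-2,3-dihydrobenzofuran-2-yl]acrylate (CNP0168827.1), via mixed anhydride 18 (not isolated)
Conditions: 17, 2,4,6-Cl3C6H2COCl, Et3N, toluene, rt; then 16, 75 °C (no DMAP)
Reagents that add atoms: none
Why: Yamaguchi-type mixed-anhydride acylation run without a nucleophilic pyridine catalyst, since reversible conjugate addition of such a catalyst to the activated angeloyl unit is what turns Z into E, and because only the acyl–O bond is formed the C1′ configuration is retained.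

Compound list
1 | 5-bromobenzofuran-3(2H)-one | O=C1COc2ccc(Br)cc21 | starting material
2 | (S)-5-bromo-2,3-dihydrobenzofuran-3-ol | C1Oc2ccc(Br)cc2[C@@H]1O | intermediate
3 | 2-(diethoxyphosphoryl)acetic acid (diethylphosphonoacetic acid) | OC(=O)CP(=O)(OCC)OCC | starting material
4 | (S)-5-bromo-2,3-dihydrobenzofuran-3-yl 2-(diethoxyphosphoryl)acetate | C1Oc2ccc(Br)cc2[C@@H]1OC(=O)CP(=O)(OCC)OCC | intermediate
5 | (S)-5-bromo-2,3-dihydrobenzofuran-3-yl 2-diazo-2-(diethoxyphosphoryl)acetate | C1Oc2ccc(Br)cc2[C@@H]1OC(=O)C(=[N+]=[N-])P(=O)(OCC)OCC | intermediate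
6 | diethyl [(3S,3aR,8bS)-7-bromo-2-oxo-2,3,3a,8b-tetrahydrofuro[3,2-b]benzofuran-3-yl]phosphonate | O=C1[C@@H](P(=O)(OCC)OCC)[C@@H]2Oc3ccc(Br)cc3[C@@H]2O1 | intermediate
7 | tributyl(1-ethoxyvinyl)stannane | CCCC[Sn](CCCC)(CCCC)C(=C)OCC | starting material
8 | diethyl [(3S,3aR,8bS)-7-(1-ethoxyvinyl)-2-oxo-2,3,3a,8b-tetrahydrofuro[3,2-b]benzofuran-3-yl]phosphonate | O=C1[C@@H](P(=O)(OCC)OCC)[C@@H]2Oc3ccc(C(=C)OCC)cc3[C@@H]2O1 | intermediate
9 | diethyl [(3S,3aR,8bS)-7-acetyl-2-oxo-2,3,3a,8b-tetrahydrofuro[3,2-b]benzofuran-3-yl]phosphonate | O=C1[C@@H](P(=O)(OCC)OCC)[C@@H]2Oc3ccc(C(C)=O)cc3[C@@H]2O1 | intermediate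
10 | diethyl [(3S,3aR,8bS)-7-[(S)-1-hydroxyethyl]-2-oxo-2,3,3a,8b-tetrahydrofuro[3,2-b]benzofuran-3-yl]phosphonate | O=C1[C@@H](P(=O)(OCC)OCC)[C@@H]2Oc3ccc([C@H](C)O)cc3[C@@H]2O1 | intermediate
11 | diethyl [(3S,3aR,8bS)-7-[(S)-1-(tert-butyldimethylsilyloxy)ethyl]-2-oxo-2,3,3a,8b-tetrahydrofuro[3,2-b]benzofuran-3-yl]phosphonate | O=C1[C@@H](P(=O)(OCC)OCC)[C@@H]2Oc3ccc([C@H](C)O[Si](C)(C)C(C)(C)C)cc3[C@@H]2O1 | intermediate
12 | (3aS,8bS)-7-[(S)-1-(tert-butyldimethylsilyloxy)ethyl]-3-methylene-3a,8b-dihydrofuro[3,2-b]benzofuran-2(3H)-one | O=C1C(=C)[C@@H]2Oc3ccc([C@H](C)O[Si](C)(C)C(C)(C)C)cc3[C@@H]2O1 | intermediate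
13 | potassium 2-[(2S,3S)-5-[(S)-1-(tert-butyldimethylsilyloxy)ethyl]-3-hydroxy-2,3-dihydrobenzofuran-2-yl]acrylate | C=C(C(=O)[O-])[C@@H]1Oc2ccc([C@H](C)O[Si](C)(C)C(C)(C)C)cc2[C@@H]1O.[K+] | intermediate
14 | methyl 2-[(2S,3S)-5-[(S)-1-(tert-butyldimethylsilyloxy)ethyl]-3-hydroxy-2,3-dihydrobenzofuran-2-yl]acrylate | C=C(C(=O)OC)[C@@H]1Oc2ccc([C@H](C)O[Si](C)(C)C(C)(C)C)cc2[C@@H]1O | intermediate
15 | methyl 2-[(2S,3S)-3-acetoxy-5-[(S)-1-(tert-butyldimethylsilyloxy)ethyl]-2,3-dihydrobenzofuran-2-yl]acrylate | C=C(C(=O)OC)[C@@H]1Oc2ccc([C@H](C)O[Si](C)(C)C(C)(C)C)cc2[C@@H]1OC(C)=O | intermediate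
16 | methyl 2-[(2S,3S)-3-acetoxy-5-[(S)-1-hydroxyethyl]-2,3-dihydrobenzofuran-2-yl]acrylate | C=C(C(=O)OC)[C@@H]1Oc2ccc([C@H](C)O)cc2[C@@H]1OC(C)=O | intermediate
17 | angelic acid, (Z)-2-methylbut-2-enoic acid | C/C=C(/C)C(=O)O | starting material
18 | (Z)-2-methylbut-2-enoic 2,4,6-trichlorobenzoic anhydride | C/C=C(/C)C(=O)OC(=O)c1c(Cl)cc(Cl)cc1Cl | intermediate
19 | methyl 2-[(2S,3S)-3-acetoxy-5-[(S)-1-{[(Z)-2-methylbut-2-enoyl]oxy}ethyl]-2,3-dihydrobenzofuran-2-yl]acrylate (CNP0168827.1) | C=C(C(=O)OC)[C@@H]1Oc2ccc([C@H](C)OC(=O)/C(C)=C\C)cc2[C@@H]1OC(C)=O | target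

Total step count: 12. Longest linear sequence: 12 steps (1 to 19); compounds 3, 7 and 17 are bought and enter directly.

Steps most likely to fail

Step 4. What may go wrong is loss of site selectivity of the doubly acceptor-substituted, more electrophilic carbenoid. It could insert at C3–H, attack the C3a–C4 arene bond or dimerise. The fallback runs from 2 back to 6, leaves the phosphonate off the carbenoid and brings it in after ring closure.
- Alcohol 2 is acylated with bromoacetyl bromide (pyridine, CH2Cl2, 0 °C) to the bromoacetate F1.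
- N,N′-ditosylhydrazine and DBU (THF, 0 °C) convert it into the diazoacetate F2.
- The milder acceptor-only carbenoid raised with the carboxamidate Rh2(NHCOCH3)4 (divalent rhodium; CH2Cl2, reflux, slow addition) should close the unsubstituted cis-fused lactone F3.
- Its lithium enolate (LiN(iPr)2, THF, −78 °C) carries O1 in the β-position, so it is kept cold and short-lived. It is quenched on carbon with ClP(OEt)2 to the phosphonite F4.
- Oxidation with air or H2O2 gives 6.

Step 9. Two things may go wrong. Hydroxide may add to the exocyclic methylene instead of the acyl carbon, which would be followed by expulsion of O1 as aryloxide. The hydroxy ester may also re-close to the lactone before it can be acetylated. The fallback runs from 12 back to 15 by a change of oxidation level that never passes through a γ-hydroxy ester.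
- iBu2AlH (CH2Cl2, −78 → 0 °C) reduces 12 to the diol F5.
- Et3SiCl/imidazole (CH2Cl2, −20 °C) silylates only the primary allylic hydroxyl and gives the mono-triethylsilyl ether F6.
- Ac2O/pyridine/DMAP puts the acetate on C3–OH to give the C3 acetate F7.
- HF·pyridine buffered with pyridine (THF, 0 °C) frees the primary allylic alcohol F8 while the secondary TBS ether stays.
- MnO2 (CH2Cl2) gives the enal F9.
- Pinnick oxidation (NaClO2, NaH2PO4, 2-methyl-2-butene, tBuOH/H2O) gives the acrylic acid F10.
- Me3SiCHN2 (toluene/MeOH) gives the methyl ester 15.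

Step 12. What may go wrong is Z-to-E isomerisation of the activated angeloyl unit, or ionisation of the alkoxy-activated benzylic alcohol during the prolonged heating that a catalyst-free acylation needs. The fallback runs from 16 to 19 and builds the Z-alkene only after a non-isomerisable acyl group is in place.
- 2-[bis(2,2,2-trifluoroethoxy)phosphoryl]propanoic acid F11 is freed from its commercial ethyl ester (LiOH, aq. THF, 0 °C).
- It is coupled to 16 (DCC, DMAP cat., CH2Cl2, 0 °C) to give the phosphonopropionate ester F12, a mixture of epimers at the phosphorus-bearing carbon.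
- Still–Gennari olefination (KN(SiMe3)2, 18-crown-6, THF, −78 °C, then acetaldehyde) should give the Z-trisubstituted enoate 19.

Further compounds
F1 | step 4 | (S)-5-bromo-2,3-dihydrobenzofuran-3-yl 2-bromoacetate | C1Oc2ccc(Br)cc2[C@@H]1OC(=O)CBr
F2 | step 4 | (S)-5-bromo-2,3-dihydrobenzofuran-3-yl 2-diazoacetate | C1Oc2ccc(Br)cc2[C@@H]1OC(=O)C=[N+]=[N-]
F3 | step 4 | (3aS,8bS)-7-bromo-3a,8b-dihydrofuro[3,2-b]benzofuran-2(3H)-one | O=C1C[C@@H]2Oc3ccc(Br)cc3[C@@H]2O1
F4 | step 4 | diethyl [(3S,3aR,8bS)-7-bromo-2-oxo-2,3,3a,8b-tetrahydrofuro[3,2-b]benzofuran-3-yl]phosphonite | O=C1[C@@H](P(OCC)OCC)[C@@H]2Oc3ccc(Br)cc3[C@@H]2O1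
F5 | step 9 | (2S,3S)-5-[(S)-1-(tert-butyldimethylsilyloxy)ethyl]-2-(3-hydroxyprop-1-en-2-yl)-2,3-dihydrobenzofuran-3-ol | C=C(CO)[C@@H]1Oc2ccc([C@H](C)O[Si](C)(C)C(C)(C)C)cc2[C@@H]1O
F6 | step 9 | (2S,3S)-5-[(S)-1-(tert-butyldimethylsilyloxy)ethyl]-2-[3-(triethylsilyloxy)prop-1-en-2-yl]-2,3-dihydrobenzofuran-3-ol | C=C(CO[Si](CC)(CC)CC)[C@@H]1Oc2ccc([C@H](C)O[Si](C)(C)C(C)(C)C)cc2[C@@H]1O
F7 | step 9 | (2S,3S)-5-[(S)-1-(tert-butyldimethylsilyloxy)ethyl]-2-[3-(triethylsilyloxy)prop-1-en-2-yl]-2,3-dihydrobenzofuran-3-yl acetate | C=C(CO[Si](CC)(CC)CC)[C@@H]1Oc2ccc([C@H](C)O[Si](C)(C)C(C)(C)C)cc2[C@@H]1OC(C)=O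
F8 | step 9 | (2S,3S)-5-[(S)-1-(tert-butyldimethylsilyloxy)ethyl]-2-(3-hydroxyprop-1-en-2-yl)-2,3-dihydrobenzofuran-3-yl acetate | C=C(CO)[C@@H]1Oc2ccc([C@H](C)O[Si](C)(C)C(C)(C)C)cc2[C@@H]1OC(C)=O
F9 | step 9 | (2S,3S)-5-[(S)-1-(tert-butyldimethylsilyloxy)ethyl]-2-(3-oxoprop-1-en-2-yl)-2,3-dihydrobenzofuran-3-yl acetate | C=C(C=O)[C@@H]1Oc2ccc([C@H](C)O[Si](C)(C)C(C)(C)C)cc2[C@@H]1OC(C)=O
F10 | step 9 | 2-[(2S,3S)-3-acetoxy-5-[(S)-1-(tert-butyldimethylsilyloxy)ethyl]-2,3-dihydrobenzofuran-2-yl]acrylic acid | C=C(C(=O)O)[C@@H]1Oc2ccc([C@H](C)O[Si](C)(C)C(C)(C)C)cc2[C@@H]1OC(C)=O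
F11 | step 12 | 2-[bis(2,2,2-trifluoroethoxy)phosphoryl]propanoic acid | CC(C(=O)O)P(=O)(OCC(F)(F)F)OCC(F)(F)F
F12 | step 12 | methyl 2-[(2S,3S)-3-acetoxy-5-[(S)-1-({2-[bis(2,2,2-trifluoroethoxy)phosphoryl]propanoyl}oxy)ethyl]-2,3-dihydrobenzofuran-2-yl]acrylate | C=C(C(=O)OC)[C@@H]1Oc2ccc([C@H](C)OC(=O)C(C)P(=O)(OCC(F)(F)F)OCC(F)(F)F)cc2[C@@H]1OC(C)=O
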